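## Analysis of the target

Compound 14, 2,3-dibromo-6-(2,4-dibromophenoxy)phenol, is a diaryl ether of two benzene rings and has no stereocenter. Ring A is numbered here C1 (OH), C2 (ether oxygen), C3 and C4 (CH), C5 and C6 (Br), and these locants are kept for the same carbons in every intermediate, whatever the systematic name says; ring B is C1' (oxygen), C2' and C4' (Br). Ring B has the ordinary ortho/para bromination pattern of a phenol and can be bought complete as 2. Ring A is the hard part: in a 2-aryloxyphenol the hydroxyl group sends electrophiles first to C4, yet C4 must stay free while C5, meta to the hydroxyl, carries bromine. The sensitive functions are the four aryl C–Br bonds (no alkyllithium reagents, low-valent metals or hydrogenation late in the route) and the electron-rich free phenol, which is easily brominated further and is best unveiled last. The plan rests on the position of C6: it carries bromine and lies between the oxygen-bearing C1 and the brominated C5. With C6 removed, C1 to C5 form a cyclopentanone whose two α-carbons are C2 and C5, so the aryloxy group and the C5 bromine can be set by ketone chemistry and C6 can return as a CBr unit inserted into a C1=C5 enol ether bond. The difficulty then lies in the direction of two enolizations and in how a brominated enol ether behaves toward a dihalocarbene.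

## Retrosynthetic reasoning

**From 14 back to 10.** No skeletal bond is cut. Phenol 14 is the enol tautomer of cyclohexadienone 13, and 13 is enone 10 with one more double bond between C2 and C3; in the forward sense it is reached through the C2 bromide 12, formed from dienolate 11. Aromatizing last takes arene directing effects out of the problem: while ring A is an enone, C5 and C6 are a dibromoalkene beside a ketone and C4 is a plain methylene. The forward reaction must raise the oxidation level at C2/C3 once and stop, without a second bromination of the phenol at C4.

**From 10 to 7 and 8.** The bonds C1–C6 and C5–C6 are cut and C1–C5 is rejoined. This contracts ring A by one carbon to the cyclopentenyl silyl ether 7 and releases C6, with its bromine, as the one-carbon reagent 8; the bicyclic tribromide 9 lies between them. C6 is the only ring carbon flanked by the carbonyl carbon and a brominated carbon, so it is the only one that can be written as a CBr unit inserted into an enol ether bond. The gain is that the 5,6-dibromo pattern is fixed by connectivity, and what remains is a cyclopentanone substituted on both α-carbons. In the forward direction the CBr2 fragment from 8 must add to a bromine-bearing enol ether, and the fused cyclopropane must then open at its ring-fusion bond. A tert-butyldimethylsilyl ether is chosen for 7 instead of the more usual trimethylsilyl ether because it survives alkoxide base and chromatography.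

**From 7 to 6.** The O–Si bond is cut, leaving bromo ketone 6. What matters is the position of the double bond: it must lie between C1 and C5, toward bromine, and not between C1 and C2. The forward silylation therefore has to enolize the C5–H next to bromine, which is the more acidic and less hindered α-hydrogen.

**From 6 to 3.** The C5–Br bond is cut, giving ketone 3 by way of silyl enol ether 5 and enolate 4. Bromine goes on C5 after the aryloxy group is on C2 because the unsubstituted methylene is where a bulky base attacks under kinetic control. A silyl enol ether then passes that regiochemistry cleanly to an electrophilic bromine source. The base must be kept away from the C–H bonds of ring B and from the α-hydrogen at C2.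

**From 3 to 1 and 2.** The C2–O bond between the cyclopentanone and the aryl oxygen is cut, giving α-chloro ketone 1 and phenol 2. Ring B arrives with both bromines and its oxygen becomes the ether oxygen. No bond to an aromatic carbon is ever made, so no metal-catalysed coupling has to tolerate aryl bromides. The forward reaction is a substitution at an activated secondary carbon by a weakly basic phenoxide.

## Alternatives that were turned down

**Alternative 1:** The ether bond O–C1' and the C2'–Br bond of ring B are cut together, so ring B appears as an aryne.
- Forward key step: the cesium salt of 3,4-dibromo-2-methoxyphenol A1 would add through oxygen to the parent aryne released by CsF from 2-(trimethylsilyl)phenyl trifluoromethanesulfonate A2. The aryl anion would then take bromine from tetrabromomethane A3 to give 1,2-dibromo-4-(2-bromophenoxy)-3-methoxybenzene A4.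
- For it: both rings stay aromatic, no oxidation-state changes are needed, and the ether and one C–Br bond form in one mild operation from A1, A2 and A3. Beyond A4 only a para-bromination of ring B and an O-demethylation remain, which is shorter than the chosen route.
- Against it: A1 is itself the unsolved problem, a 1,2-dioxygenated benzene brominated where electrophilic bromination does not go. The C4' bromine must then be put in on A4, where C4 of ring A, para to the methoxy group, competes with C4' of the ortho-brominated ring B. The aryl anion formed from A2 must also be brominated by A3 faster than it is protonated, which is less secure than simple aryne O-arylation.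
- Comparison: the chosen strategy is longer, but it sets the ring A pattern by construction and brings ring B in complete as 2.

**Alternative 2:** Ring B is taken apart at C1'–C2' and C5'–C6'.
- Forward key step: 3,5-dibromo-2H-pyran-2-one A5 would take up the ethynyl ether of ring A, 1,2-dibromo-4-(ethynyloxy)-3-methoxybenzene A6, across its C3 and C6 in a Diels–Alder reaction. The bridged lactone would aromatize by decarboxylative cycloreversion to 1,2-dibromo-4-(2,4-dibromophenoxy)-3-methoxybenzene A7.
- For it: both ring B bromines are fixed by A5, the polarity of A6 matches that of A5 so the oxygen-bearing carbon ends next to the C3 bromine, and the extrusion is irreversible. Only an O-demethylation separates A7 from 14. On regiocontrol of ring B it is at least as strong as the chosen route, since no enolate selectivity is involved.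
- Against it: it spends the ring-forming step on the ring that can be bought as 2, while A6 must still be made from A1 and inherits the whole ring A problem. Aryl ethynyl ethers are normally made through dichlorovinyl ethers and alkyllithium bases, which aryl bromides do not tolerate, and A6 would be thermally fragile at the temperatures a cycloaddition to A5 needs.
- Comparison: the chosen route puts its one demanding step on ring A, where the difficulty is.

**Alternative 3:** Ring A is cut at C2–C3 and C5–C6.
- Forward key step: an alkoxide base would take 1-(2,4-dibromophenoxy)propan-2-one A8 through Michael addition of its aryloxy-bearing carbon to ethyl acrylate A9, then Claisen cyclization of its methyl carbon onto the ester, to give racemic 4-(2,4-dibromophenoxy)cyclohexane-1,3-dione A10.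
- For it: A8 is one alkylation from 2, and its annulation with A9 is a classical one-flask reaction. Bromination of A10 at C6 between the carbonyls and conversion of the C5 carbonyl into a vinyl bromide would reach compound 10 of the present route one step earlier. On step economy and on how well established each reaction is, this alternative is as strong as or stronger than the chosen one, and it also aromatizes late.
- Against it: two regiochemical choices rest on small biases. The Michael addition to A9 must start from the aryloxymethylene and not from the methyl group of A8, or the aryloxy group ends between the carbonyls. The two carbonyls of brominated A10 exchange through enol tautomers and differ only in a neighbouring aryloxy group, yet one must be selected for conversion to C–Br. The wrong choice gives an isomer of 10 that aromatizes to an isomer of 14 that is hard to separate.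
- Comparison: in the chosen route C1 is the only carbonyl carbon there ever is, and the bromines on C5 and C6 are tied to the bond the carbene enters, so this ambiguity cannot arise. The cost is one extra step and one step without direct precedent.

Key step: step 5

Remark on the chemistry: 14 is achiral, so 1 is used as the racemate and every sp3 stereocenter on the way is carried as a racemate or diastereomer mixture, to be erased in steps 4 to 6.

## Route

**Step 1**
Reactants: 1 2-chlorocyclopentan-1-one (racemic); 2 2,4-dibromophenol
Product: 3 2-(2,4-dibromophenoxy)cyclopentan-1-one (racemic)
Conditions: K2CO3, KI (cat.), acetone, reflux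
Reagents that add atoms: none
Why: Williamson ether synthesis by SN2 displacement at an α-halo ketone; the carbonyl accelerates substitution, iodide exchange (Finkelstein) improves the leaving group, and the weakly basic phenoxide of 2 should not trigger Favorskii rearrangement. The new stereocenter at C2 forms racemic and does not matter.

**Step 2**
Reactants: 3 2-(2,4-dibromophenoxy)cyclopentan-1-one
Product: 5 {[5-(2,4-dibromophenoxy)cyclopent-1-en-1-yl]oxy}trimethylsilane (racemic), via lithium enolate 4 (not isolated)
Conditions: LiN(iPr)2 (1.05 equiv), THF, −78 °C; Me3SiCl, −78 → 0 °C
Reagents that add atoms: chlorotrimethylsilane, C[Si](C)(C)Cl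
Why: Kinetic enolate formation and O-silylation; the hindered amide should remove a proton from the open C5 methylene faster than from the C2 methine, which is shielded by the ortho-brominated aryloxy group and would place the enolate carbon next to oxygen lone pairs. One equivalent of base at −78 °C is consumed by the ketone well before the far less acidic C3'–H between the two bromines of ring B can be metalated.

**Step 3**
Reactants: 5 {[5-(2,4-dibromophenoxy)cyclopent-1-en-1-yl]oxy}trimethylsilane
Product: 6 2-bromo-5-(2,4-dibromophenoxy)cyclopentan-1-one (racemic cis/trans mixture)
Conditions: NBS, NaHCO3, THF, −78 → 0 °C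
Reagents that add atoms: N-bromosuccinimide, O=C1CCC(=O)N1Br
Why: Electrophilic bromination of a silyl enol ether, which delivers bromine only to the enol carbon C5; the deactivated dibromophenyl ring does not compete. C5 becomes a stereocenter without control, and the mixture is used as such because C5 is flattened again in step 4.

**Step 4**
Reactants: 6 2-bromo-5-(2,4-dibromophenoxy)cyclopentan-1-one
Product: 7 tert-butyl{[2-bromo-5-(2,4-dibromophenoxy)cyclopent-1-en-1-yl]oxy}dimethylsilane (racemic)
Conditions: tBuMe2SiOTf, Et3N, CH2Cl2, −78 → 0 °C
Reagents that add atoms: tert-butyldimethylsilyl trifluoromethanesulfonate, CC(C)(C)[Si](C)(C)OS(=O)(=O)C(F)(F)F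
Why: Soft enolization (O-silylation by the silyl triflate, then deprotonation of the silyloxocarbenium ion by the amine); the C5–H next to bromine is the more acidic and less hindered of the two α-hydrogens, so the double bond should form between C1 and C5. The tert-butyldimethylsilyl ether tolerates chromatography on Et3N-deactivated silica, which removes any C1=C2 isomer, and later the alkoxide of step 5.

**Step 5**
Reactants: 7 tert-butyl{[2-bromo-5-(2,4-dibromophenoxy)cyclopent-1-en-1-yl]oxy}dimethylsilane; 8 bromoform
Product: 10 2,3-dibromo-6-(2,4-dibromophenoxy)cyclohex-2-en-1-one (racemic), via tribromocyclopropane 9 (not isolated)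
Conditions: CHBr3 (3 equiv), KOtBu (2.5 equiv, in portions), hexane/toluene, −30 °C → rt
Reagents that add atoms: bromoform (compound 8), BrC(Br)Br
Why: Proposed new method: the closest known reaction type is dihalocarbene addition to cyclic silyl enol ethers with ring expansion to 2-halocycloalk-2-enones, and dihalocarbenes are also known to add to vinyl bromides, but the two have not been combined on a 2-bromo silyl enol ether. Alkoxide α-elimination of 8 gives singlet dibromocarbene, which adds to the C1=C5 bond of 7 in a concerted cheletropic (2+1) addition that closes the three-membered ring of 9 (bonds C1–C6 and C5–C6); the siloxy group keeps this alkene nucleophilic despite the bromine on C5, and it is the only electron-rich alkene in 7, the benzene rings being inert to the carbene. In 9 the endo bromide on C6 is aligned with the strained fusion bond C1–C5, so this bond opens in a disrotatory two-electron electrocyclic process as bromide leaves, turning the bicyclo[3.1.0]hexane into the six-membered ring as a siloxy-stabilized allyl cation (C1–C6–C5). Bromide then takes the silyl group from oxygen as tBuMe2SiBr and leaves the enone with bromine on both C5 and C6. Besides the site of addition, the selectivity that matters is which cyclopropane bond breaks: loss of the bridgehead C5 bromide with cleavage of C1–C6 would give an exocyclic dibromomethylene ketone, but fusion-bond opening is the fast path in bicyclo[3.1.0]hexanes and puts the cationic termini on the oxygen-bearing C1 and the ring carbon C5. No lasting stereocenter is created, since the cyclopropane centres vanish on opening and C2 stays racemic. The tert-butyldimethylsilyl ether resists the alkoxide, and keeping 8 in excess over KOtBu protects the β-bromo enone from addition–elimination.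

**Step 6**
Reactants: 10 2,3-dibromo-6-(2,4-dibromophenoxy)cyclohex-2-en-1-one
Product: 14 2,3-dibromo-6-(2,4-dibromophenoxy)phenol, via lithium dienolate 11 (not isolated), via bromo ketone 12 (not isolated), via dienone 13 (not isolated)
Conditions: LiN(SiMe3)2, THF, −78 °C; NBS (1.0 equiv); DBU, −78 °C → rt; aq. NH4Cl
Reagents that add atoms: none
Why: Classical α-halogenation/dehydrohalogenation aromatization of a cyclohexenone: kinetic α'-enolization at the aryloxy-bearing carbon (C2 in ring A locants, the only α' position) gives cross-conjugated dienolate 11, which one equivalent of NBS brominates at that carbon. The tertiary α-bromo-α-aryloxy ketone 12 loses HBr toward C3 under DBU, and dienone 13, the keto tautomer of a phenol with a CH2 at C4, aromatizes at once. Consuming exactly one equivalent of the bromine source at −78 °C before the base is added keeps positive bromine away from the phenoxide.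

## Compound list

1 | 2-chlorocyclopentan-1-one (racemic) | O=C1CCCC1Cl | starting material
2 | 2,4-dibromophenol | Oc1ccc(Br)cc1Br | starting material
3 | 2-(2,4-dibromophenoxy)cyclopentan-1-one (racemic) | O=C1CCCC1Oc1ccc(Br)cc1Br | intermediate
4 | lithium 5-(2,4-dibromophenoxy)cyclopent-1-en-1-olate (racemic; not isolated) | [Li+].[O-]C1=CCCC1Oc1ccc(Br)cc1Br | intermediate
5 | {[5-(2,4-dibromophenoxy)cyclopent-1-en-1-yl]oxy}trimethylsilane (racemic) | C[Si](C)(C)OC1=CCCC1Oc1ccc(Br)cc1Br | intermediate
6 | 2-bromo-5-(2,4-dibromophenoxy)cyclopentan-1-one (racemic cis/trans mixture) | O=C1C(Br)CCC1Oc1ccc(Br)cc1Br | intermediate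
7 | tert-butyl{[2-bromo-5-(2,4-dibromophenoxy)cyclopent-1-en-1-yl]oxy}dimethylsilane (racemic) | CC(C)(C)[Si](C)(C)OC1=C(Br)CCC1Oc1ccc(Br)cc1Br | intermediate
8 | bromoform | BrC(Br)Br | starting material
9 | tert-butyl{[5,6,6-tribromo-2-(2,4-dibromophenoxy)bicyclo[3.1.0]hexan-1-yl]oxy}dimethylsilane (cis-fused racemic diastereomer mixture; not isolated) | CC(C)(C)[Si](C)(C)OC12C(Oc3ccc(Br)cc3Br)CCC1(Br)C2(Br)Br | intermediate
10 | 2,3-dibromo-6-(2,4-dibromophenoxy)cyclohex-2-en-1-one (racemic) | O=C1C(Br)=C(Br)CCC1Oc1ccc(Br)cc1Br | intermediate
11 | lithium 5,6-dibromo-2-(2,4-dibromophenoxy)cyclohexa-1,5-dien-1-olate (not isolated) | [Li+].[O-]C1=C(Oc2ccc(Br)cc2Br)CCC(Br)=C1Br | intermediate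
12 | 2,3,6-tribromo-6-(2,4-dibromophenoxy)cyclohex-2-en-1-one (racemic; not isolated) | O=C1C(Br)=C(Br)CCC1(Br)Oc1ccc(Br)cc1Br | intermediate
13 | 2,3-dibromo-6-(2,4-dibromophenoxy)cyclohexa-2,5-dien-1-one (not isolated) | O=C1C(Br)=C(Br)CC=C1Oc1ccc(Br)cc1Br | intermediate
14 | 2,3-dibromo-6-(2,4-dibromophenoxy)phenol | Oc1c(Oc2ccc(Br)cc2Br)ccc(Br)c1Br | target

## Step count and risk

Total step count: 6. Longest linear sequence: 6 steps (from 1, or from 2, to 14).

**Step 5 (key step, Proposed new method).**
- What may go wrong: the bromine on C5 may slow carbene addition so far that the carbene is lost to side reactions before it adds. The cyclopropane may open at the external C1–C6 bond with loss of the bridgehead bromide, which leaves a five-membered ring. tert-Butoxide may attack the β-carbon of the product by addition–elimination once the enone is free.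
- Fallback (known chemistry only; leaves the ring expansion, sets out from 2, returns at 14): 1,2-dibromo-4-fluorobenzene F1 is lithiated between fluorine and bromine with LiN(iPr)2 at −78 °C and formylated with DMF to give 2,3-dibromo-6-fluorobenzaldehyde F2. Nucleophilic aromatic substitution of the formyl-activated fluoride by 2 (K2CO3, DMF, 90 °C) gives 2,3-dibromo-6-(2,4-dibromophenoxy)benzaldehyde F3. Baeyer–Villiger oxidation with mCPBA gives 2,3-dibromo-6-(2,4-dibromophenoxy)phenyl formate F4, and methanolysis (K2CO3, MeOH) gives 14.

**Step 4.**
- What may go wrong: enolization toward the aryloxy-bearing C2 instead of the bromine-bearing C5. The difference in acidity and hindrance between the two α-hydrogens is real but not large, so the silylation may be poorly regioselective.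
- Fallback (fixes the double bond by construction; sets out from 6, returns at 10): dehydrobromination of 6 (Li2CO3, LiBr, DMF, 100 °C) gives 5-(2,4-dibromophenoxy)cyclopent-2-en-1-one F5. Addition of Br2 (CH2Cl2, 0 °C) gives 2,3-dibromo-5-(2,4-dibromophenoxy)cyclopentan-1-one F6, and Et3N removes HBr to leave 2-bromo-5-(2,4-dibromophenoxy)cyclopent-2-en-1-one F7. 1,4-Hydrosilylation (Et3SiH, cat. RhCl(PPh3)3) can place the enol ether double bond only between C1 and C5 and gives {[2-bromo-5-(2,4-dibromophenoxy)cyclopent-1-en-1-yl]oxy}triethylsilane F8. F8 takes the place of 7 in step 5, so the route is rejoined at 10.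

**Step 2.**
- What may go wrong: deprotonation at the aryloxy-bearing methine, whose hydrogen is the more acidic one thermodynamically, which would put bromine on C2 in step 3. Metalation of ring B between its bromines is possible if base is in excess.
- Fallback (enamine instead of enolate; sets out from 3, returns at 6): condensation of 3 with pyrrolidine (cat. TsOH, toluene, water removal) gives 1-[5-(2,4-dibromophenoxy)cyclopent-1-en-1-yl]pyrrolidine F9, whose double bond avoids the substituted carbon because of A(1,3) strain. NBS at −78 °C followed by aqueous hydrolysis of the α-bromo iminium ion gives 6.

**Step 6.**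
- What may go wrong: transfer of positive bromine from 12 or from residual NBS to the phenoxide as it forms, which would brominate C4. Addition–elimination of the amidine base at the bromine-bearing β-carbon before aromatization is also possible.
- Fallback (no electrophilic halogen; sets out from 10, returns at 14): direct dehydrogenation with DDQ (cat. TsOH, dioxane, 90 °C). DDQ abstracts hydride from C3 of the C1/C2 enol, and the resulting dienone 13 tautomerizes to 14 with no isolated intermediate.

## Further compounds

F1 | step 5 | 1,2-dibromo-4-fluorobenzene | Fc1ccc(Br)c(Br)c1
F2 | step 5 | 2,3-dibromo-6-fluorobenzaldehyde | O=Cc1c(F)ccc(Br)c1Br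
F3 | step 5 | 2,3-dibromo-6-(2,4-dibromophenoxy)benzaldehyde | O=Cc1c(Oc2ccc(Br)cc2Br)ccc(Br)c1Br
F4 | step 5 | 2,3-dibromo-6-(2,4-dibromophenoxy)phenyl formate | O=COc1c(Oc2ccc(Br)cc2Br)ccc(Br)c1Br
F5 | step 4 | 5-(2,4-dibromophenoxy)cyclopent-2-en-1-one (racemic) | O=C1C=CCC1Oc1ccc(Br)cc1Br
F6 | step 4 | 2,3-dibromo-5-(2,4-dibromophenoxy)cyclopentan-1-one (racemic diastereomer mixture) | O=C1C(Br)C(Br)CC1Oc1ccc(Br)cc1Br
F7 | step 4 | 2-bromo-5-(2,4-dibromophenoxy)cyclopent-2-en-1-one (racemic) | O=C1C(Br)=CCC1Oc1ccc(Br)cc1Br
F8 | step 4 | {[2-bromo-5-(2,4-dibromophenoxy)cyclopent-1-en-1-yl]oxy}triethylsilane (racemic) | CC[Si](CC)(CC)OC1=C(Br)CCC1Oc1ccc(Br)cc1Br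
F9 | step 2 | 1-[5-(2,4-dibromophenoxy)cyclopent-1-en-1-yl]pyrrolidine (racemic) | C1CCN(C1)C1=CCCC1Oc1ccc(Br)cc1Br
F0 | step 6 | none | none
A1 | alternative 1 | 3,4-dibromo-2-methoxyphenol | COc1c(O)ccc(Br)c1Br
A2 | alternative 1 | 2-(trimethylsilyl)phenyl trifluoromethanesulfonate | C[Si](C)(C)c1ccccc1OS(=O)(=O)C(F)(F)F
A3 | alternative 1 | tetrabromomethane | BrC(Br)(Br)Br
A4 | alternative 1 | 1,2-dibromo-4-(2-bromophenoxy)-3-methoxybenzene | COc1c(Oc2ccccc2Br)ccc(Br)c1Br
A5 | alternative 2 | 3,5-dibromo-2H-pyran-2-one | O=C1OC=C(Br)C=C1Br
A6 | alternative 2 | 1,2-dibromo-4-(ethynyloxy)-3-methoxybenzene | COc1c(OC#C)ccc(Br)c1Br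
A7 | alternative 2 | 1,2-dibromo-4-(2,4-dibromophenoxy)-3-methoxybenzene | COc1c(Oc2ccc(Br)cc2Br)ccc(Br)c1Br
A8 | alternative 3 | 1-(2,4-dibromophenoxy)propan-2-one | CC(=O)COc1ccc(Br)cc1Br
A9 | alternative 3 | ethyl acrylate | C=CC(=O)OCC
A10 | alternative 3 | 4-(2,4-dibromophenoxy)cyclohexane-1,3-dione (racemic) | O=C1CCC(Oc2ccc(Br)cc2Br)C(=O)C1
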